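**Remark on the structure (assumption):** the SMILES is read as (1R,3S) in the ring with bromine cis to the side chain, (2R) at the acetate carbon and Z at the trisubstituted olefin. 2-Methylcyclohex-2-en-1-one and methyl (S)-2,2-dimethyl-1,3-dioxolane-4-carboxylate are taken as commercial.

## Analysis of the target

Target 21 is a C15 dibromo sesquiterpenoid acetate, numbered here as C1 (CH2Br), C2 (CHOAc), C3 (olefinic, methyl C15), C4 (olefinic CH), C5 (CH2) and ring A = C6 (CH), C7 (bearing exocyclic methylene C14), C8, C9 (CH2), C10 (CHBr), C11 (quaternary, methyls C12 and C13). Ring A holds C6 (R) and C10 (S) in a 1,3-cis relationship across C11, so bromine and side chain are both equatorial. The third stereocentre, C2 (R), is five bonds from the ring and cannot be controlled from it. The C3=C4 olefin is Z, with C2 and C5 on the same side. Sensitive groups are the neopentyl secondary bromide at C10 (elimination, methyl shift on ionisation, very slow SN2), the exocyclic C7=C14 olefin (acid isomerisation into the ring), the β-bromo acetate at C1/C2 (epoxide formation and acyl migration under base) and the allylic C2–O bond. The hard points are the equatorial bromide on a neopentyl carbon, the C6–C5 bond wedged between quaternary C11 and sp2 C7 with a regiodefined exocyclic olefin, and independent control of C2 and the Z geometry. The feature the route exploits is the array C7(=C14)–C6–C11(C12)(C13): with C14 read as a carbonyl oxygen it is a β,β-dimethyl ketone whose α-carbon C6 is bonded to C5, and C5 is allylic to C3=C4. This is the retron of a cuprate conjugate addition followed by enolate allylation, and it places the fragment union at the most hindered bond of the molecule.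

## Retrosynthetic reasoning

**C1–Br and the acetate (21 ⇒ 20 ⇒ 18).** The β-bromo acetate is the most base-sensitive part, so it is made last. The primary bromide comes from sulfonate 20 by SN2, and 20 from diol 18 by selective primary sulfonylation and acetylation. No bond to C2 is touched, so C2 is carried unchanged from a chiral-pool diol.

**C10–Br (18 ⇒ 17 ⇒ 16).** An equatorial bromide on a neopentyl ring carbon is only realistic by SN2 on an axial oxygen leaving group. The C10–Br bond is therefore cut back to alcohol 16 with the opposite C10 configuration, its oxygen trans to the C6 side chain. The diol is masked as the acetonide (17) while this is done.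

**C7=C14 (16 ⇒ 15 ⇒ 14).** The exocyclic methylene is cut back to the ketone of 14. The carbonyl is what makes C6 nucleophilic, and a non-basic methylenation places the olefin without regiochemical doubt and without epimerising C6.

**C6–C5 and C11–C13 (14 ⇒ 4 + 12, key disconnection).** Both bonds at the congested centre are cut together. Adding a methyl nucleophile to the β-carbon of enone 4 creates quaternary C11 and gives enolate 13 with its double bond fixed toward C6; deprotonation of the saturated ketone would enolise toward C8 instead. Enolate 13 is alkylated by the complete side chain as allylic bromide 12. The C10 silyloxy group steers the electrophile to the opposite face, which gives the trans relationship that the later inversion at C10 needs. The precursors are a seven-carbon enone and a six-carbon bromide of similar size.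

**Enone 4 (4 ⇒ 3 ⇒ 2 ⇒ 1).** The C10 oxygen stereocentre comes from catalytic asymmetric 1,2-reduction of enone 1. Allylic oxidation of silyl ether 3 then places the carbonyl at the ring CH2 that becomes C7.

**Bromide 12 (12 ⇒ 11 ⇒ 10 ⇒ 9 ⇒ 7 ⇒ 5).** The Z olefin is cut back to ynoate 9, because syn addition of a methylcopper reagent across the triple bond puts C15 on C3 and leaves C5 and C2 cis. The ynoate comes from alkyne 7 and this from glycerate 5, whose stereocentre becomes C2 and whose two oxygens become the C1/C2 diol.

## Alternatives that were turned down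

**Alternative 1:** Disconnection of the ring bond C6–C11 (the textbook, biomimetic cut). The forward key step is a bromonium-initiated cation–olefin cyclisation of acyclic trienyl bromoacetate A1: an electrophilic bromine donor attacks C10=C11, C6 closes onto C11 through a chair, and the C7 cation loses a proton from C14 to give 21 directly. It was turned down for four reasons.
- An achiral bromine donor cannot distinguish the faces of the remote C10=C11 olefin while C2 is already fixed, so 21 would form with its ring-enantiomeric diastereomer in equal amounts; enantioselective variants depend on aryl terminators.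
- The C7 cation can lose a proton from C14, C8 or C6, so olefin regioisomers are expected.
- A1 offers three nucleophilic olefins and a participating acetate to the electrophile.
- A1 needs the same Z-olefin and C2 chemistry as the chosen route, so little is saved and the least selective step comes last.

**Alternative 2:** Disconnection of C6–C5 by a [3,3] shift. The forward key step is a Johnson orthoester Claisen rearrangement of allylic alcohol A2 to ester A3, which sets C6, adds C5 and C4 and creates the exocyclic C7=C14 olefin in one step. It was turned down because only two carbons are added. A2 costs three extra steps from enolate 13 (enol triflate, carbonylation, reduction). A3 then needs half-reduction, a Z-selective trisubstituted olefination and a reagent-controlled creation of C2, at least six further steps, all on the most valuable intermediate.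

**Alternative 3:** Chiral-pool strain release from (1R,5R)-β-pinene A4. Its ten carbons map onto C5–C14 of 21: bridge CH2 = C5, remote bridgehead = C10, exocyclic methylene = C14. Opening the cyclobutane bond between the remote bridgehead and the CH2 bridge, with bromine delivered to the bridgehead with retention, would give dibromide A5, a few steps from the target. It was turned down because every known opening of the pinane cyclobutane (cation, radical or metal allyl generated at the olefin) breaks the bond from the allylic bridgehead to the gem-dimethyl carbon and leads to p-menthane skeletons. The distal bond has no activating group, nucleophilic bromide delivery would invert and give the trans isomer, and A4 is the less abundant enantiomer.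

Key step: step 9

## Steps

Step 1
Reactants: 1 2-methylcyclohex-2-en-1-one
Product: 2 (1R)-2-methylcyclohex-2-en-1-ol
Conditions: (S)-1-methyl-3,3-diphenyltetrahydro-1H,3H-pyrrolo[1,2-c][1,3,2]oxazaborole (10 mol %), catecholborane, toluene, −78 °C; aq. NaOH work-up
Reagents that add atoms: none
Why: Corey–Bakshi–Shibata reduction; the enone carbon chain acts as the large substituent, so the (S)-oxazaborolidine–borane complex should deliver hydride to the face that gives the (1R)-allylic alcohol by 1,2-reduction. This carbinol carbon becomes C10 of the target.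

Step 2
Reactants: 2 (1R)-2-methylcyclohex-2-en-1-ol
Product: 3 tert-butyldimethyl{[(1R)-2-methylcyclohex-2-en-1-yl]oxy}silane
Conditions: TBSCl, imidazole, DMF, 23 °C
Reagents that add atoms: tert-butyldimethylsilyl chloride, CC(C)(C)[Si](C)(C)Cl
Why: Standard silylation; the bulky silyl ether should survive the oxidation, the cuprate and the enolate chemistry and later biases the ring conformation.

Step 3
Reactants: 3 tert-butyldimethyl{[(1R)-2-methylcyclohex-2-en-1-yl]oxy}silane
Product: 4 (4R)-4-[(tert-butyldimethylsilyl)oxy]-3-methylcyclohex-2-en-1-one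
Conditions: CrO3, 3,5-dimethylpyrazole, CH2Cl2, −20 °C
Reagents that add atoms: chromium trioxide, O=[Cr](=O)=O
Why: Allylic oxidation with the CrO3–3,5-dimethylpyrazole complex; hydrogen abstraction at the ring CH2 next to the olefinic CH and oxidation at that terminus should give the enone. The silyloxy-bearing C–H is shielded and the stereocentre is not touched.

Step 4
Reactants: 5 methyl (4S)-2,2-dimethyl-1,3-dioxolane-4-carboxylate
Product: 7 (4R)-4-ethynyl-2,2-dimethyl-1,3-dioxolane, via aldehyde 6 (not isolated)
Conditions: i-Bu2AlH, CH2Cl2, −78 °C; then MeOH, K2CO3, dimethyl (1-diazo-2-oxopropyl)phosphonate, −78 → 23 °C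
Reagents that add atoms: dimethyl (1-diazo-2-oxopropyl)phosphonate, CC(=O)C(=[N+]=[N-])P(=O)(OC)OC
Why: Half-reduction of the ester to the aluminium hemiacetal and in situ Ohira–Bestmann homologation (Seyferth–Gilbert type). The α-alkoxy aldehyde 6 is never isolated, which limits epimerisation of the centre that becomes C2; the descriptor changes from S to R only through the priority change.

Step 5
Reactants: 7 (4R)-4-ethynyl-2,2-dimethyl-1,3-dioxolane
Product: 9 methyl 3-[(4R)-2,2-dimethyl-1,3-dioxolan-4-yl]prop-2-ynoate, via lithium acetylide 8 (not isolated)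
Conditions: n-BuLi, THF, −78 °C; then ClCO2Me, −78 → 0 °C
Reagents that add atoms: methyl chloroformate, COC(=O)Cl; n-butyllithium, [Li]CCCC (lithium of 8 only)
Why: Deprotonation of the terminal alkyne and C-acylation of the acetylide with the chloroformate; the stereocentre is not involved.

Step 6
Reactants: 9 methyl 3-[(4R)-2,2-dimethyl-1,3-dioxolan-4-yl]prop-2-ynoate
Product: 10 methyl (2Z)-3-[(4R)-2,2-dimethyl-1,3-dioxolan-4-yl]but-2-enoate
Conditions: Me2CuLi (from MeLi and CuI), THF, −78 °C; MeOH quench at −78 °C, then aq. NH4Cl
Reagents that add atoms: lithium dimethylcuprate, [Li+].C[Cu-]C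
Why: syn-Carbocupration of the ynoate; methyl and copper add to the same face and protonation with retention should give the (Z)-β-methyl enoate, with the ester carbon (C5) and the dioxolane carbon (C2) cis. The low temperature prevents isomerisation of the vinylcopper through its allenolate.

Step 7
Reactants: 10 methyl (2Z)-3-[(4R)-2,2-dimethyl-1,3-dioxolan-4-yl]but-2-enoate
Product: 11 (2Z)-3-[(4R)-2,2-dimethyl-1,3-dioxolan-4-yl]but-2-en-1-ol
Conditions: i-Bu2AlH, CH2Cl2, −78 °C; potassium sodium tartrate work-up
Reagents that add atoms: none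
Why: 1,2-Reduction of the enoate; olefin geometry and acetonide are unaffected.

Step 8
Reactants: 11 (2Z)-3-[(4R)-2,2-dimethyl-1,3-dioxolan-4-yl]but-2-en-1-ol
Product: 12 (4R)-4-[(2Z)-4-bromobut-2-en-2-yl]-2,2-dimethyl-1,3-dioxolane
Conditions: CBr4, PPh3, 2,6-lutidine, CH2Cl2, −20 °C
Reagents that add atoms: carbon tetrabromide, BrC(Br)(Br)Br
Why: Appel reaction at a primary allylic alcohol, SN2 at the oxyphosphonium carbon without allylic transposition. Cold, buffered conditions should preserve the Z geometry and the acetonide; the bromide is used at once.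

Step 9
Reactants: 4 (4R)-4-[(tert-butyldimethylsilyl)oxy]-3-methylcyclohex-2-en-1-one; 12 (4R)-4-[(2Z)-4-bromobut-2-en-2-yl]-2,2-dimethyl-1,3-dioxolane
Product: 14 (2S,4R)-4-[(tert-butyldimethylsilyl)oxy]-2-{(2Z)-3-[(4R)-2,2-dimethyl-1,3-dioxolan-4-yl]but-2-en-1-yl}-3,3-dimethylcyclohexan-1-one, via lithium enolate 13 (not isolated)
Conditions: Me2CuLi (from MeLi and CuI), Et2O, −40 → 0 °C; then 12, HMPA, THF, −40 → 0 °C
Reagents that add atoms: lithium dimethylcuprate, [Li+].C[Cu-]C (methyl group of 14 and lithium of 13)
Why: Tandem conjugate addition–enolate alkylation (three-component coupling): the cuprate adds methyl to C3 of enone 4 through a β-cuprio adduct of trivalent copper and reductive elimination, which creates the quaternary carbon and releases enolate 13 with its double bond fixed between C1 and C2. Enolate 13 is then C-alkylated by SN2 attack on the primary allylic bromide 12 under HMPA activation; the closest known reaction type is the one-pot cuprate addition to a cyclohexenone with trapping by an allylic halide. No ring is closed in this step. The one new stereocentre, C2 of 14 (C6 of the target), is controlled by the C4 silyloxy group: in the half-chair with the silyloxy group pseudo-equatorial the pseudo-axial C3 methyl blocks one face and the electrophile enters axially on the other, anti to oxygen. In the other half-chair the face free of the axial methyl carries the axial silyloxy group 1,3-syn to the incoming carbon, so both conformers should lead to the 2,4-trans product. The step needs C- over O-alkylation and C2 over C6 alkylation, which kinetic conditions, excess 12 and the absence of a proton source should secure. It also needs SN2 over SN2′, favoured by the primary versus fully substituted allyl termini, and retention of the Z geometry, since 12 does not ionise under basic conditions. The γ-silyloxy group is a poor leaving group, so reductive loss from the enone should not compete with addition.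

Step 10
Reactants: 14 (2S,4R)-4-[(tert-butyldimethylsilyl)oxy]-2-{(2Z)-3-[(4R)-2,2-dimethyl-1,3-dioxolan-4-yl]but-2-en-1-yl}-3,3-dimethylcyclohexan-1-one
Product: 15 tert-butyl{[(1R,3R)-3-{(2Z)-3-[(4R)-2,2-dimethyl-1,3-dioxolan-4-yl]but-2-en-1-yl}-2,2-dimethyl-4-methylidenecyclohexyl]oxy}dimethylsilane
Conditions: Zn, CH2Br2, TiCl4, THF (reagent pre-formed at 0 °C); then 14, CH2Cl2, 23 °C
Reagents that add atoms: dibromomethane, BrCBr
Why: Lombardo methylenation; the non-basic zinc–titanium methylene reagent should convert the hindered, enolisable ketone without epimerising the adjacent centre C6, which a basic phosphorus ylide could not guarantee.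

Step 11
Reactants: 15 tert-butyl{[(1R,3R)-3-{(2Z)-3-[(4R)-2,2-dimethyl-1,3-dioxolan-4-yl]but-2-en-1-yl}-2,2-dimethyl-4-methylidenecyclohexyl]oxy}dimethylsilane
Product: 16 (1R,3R)-3-{(2Z)-3-[(4R)-2,2-dimethyl-1,3-dioxolan-4-yl]but-2-en-1-yl}-2,2-dimethyl-4-methylidenecyclohexan-1-ol
Conditions: Bu4NF, THF, 50 °C
Reagents that add atoms: none
Why: Fluoride cleavage of the secondary silyl ether; the acetonide and both olefins are inert.

Step 12
Reactants: 16 (1R,3R)-3-{(2Z)-3-[(4R)-2,2-dimethyl-1,3-dioxolan-4-yl]but-2-en-1-yl}-2,2-dimethyl-4-methylidenecyclohexan-1-ol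
Product: 17 (4R)-4-{(2Z)-4-[(1R,3S)-3-bromo-2,2-dimethyl-6-methylidenecyclohexyl]but-2-en-2-yl}-2,2-dimethyl-1,3-dioxolane
Conditions: CBr4, PPh3, CH2Cl2, 0 → 40 °C
Reagents that add atoms: carbon tetrabromide, BrC(Br)(Br)Br
Why: Appel reaction with inversion; the oxyphosphonium group reacts from the chair in which it is axial and the side chain equatorial, so bromide enters on the equatorial trajectory. C10 becomes (S) with bromine cis to the side chain, and no base is present to promote elimination.

Step 13
Reactants: 17 (4R)-4-{(2Z)-4-[(1R,3S)-3-bromo-2,2-dimethyl-6-methylidenecyclohexyl]but-2-en-2-yl}-2,2-dimethyl-1,3-dioxolane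
Product: 18 (2R,3Z)-5-[(1R,3S)-3-bromo-2,2-dimethyl-6-methylidenecyclohexyl]-3-methylpent-3-ene-1,2-diol
Conditions: AcOH–H2O (4:1), 40 °C
Reagents that add atoms: none
Why: Acid hydrolysis of the isopropylidene acetal under conditions too mild to isomerise the exocyclic olefin, ionise the allylic C2–O bond or disturb the secondary bromide.

Step 14
Reactants: 18 (2R,3Z)-5-[(1R,3S)-3-bromo-2,2-dimethyl-6-methylidenecyclohexyl]-3-methylpent-3-ene-1,2-diol
Product: 20 (2R,3Z)-2-(acetyloxy)-5-[(1R,3S)-3-bromo-2,2-dimethyl-6-methylidenecyclohexyl]-3-methylpent-3-en-1-yl 4-methylbenzenesulfonate, via hydroxy tosylate 19 (not isolated)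
Conditions: TsCl, Et3N, Bu2SnO (cat.), CH2Cl2, 0 → 23 °C; then Ac2O, 4-(dimethylamino)pyridine (cat.), 23 °C
Reagents that add atoms: 4-methylbenzenesulfonyl chloride, Cc1ccc(cc1)S(Cl)(=O)=O; acetic anhydride, CC(=O)OC(C)=O
Why: Stannylene-catalysed sulfonylation is selective for the primary hydroxyl of a 1,2-diol; the remaining allylic secondary alcohol is acetylated in the same flask, so no hydroxy sulfonate is handled under base.

Step 15
Reactants: 20 (2R,3Z)-2-(acetyloxy)-5-[(1R,3S)-3-bromo-2,2-dimethyl-6-methylidenecyclohexyl]-3-methylpent-3-en-1-yl 4-methylbenzenesulfonate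
Product: 21 (2R,3Z)-1-bromo-5-[(1R,3S)-3-bromo-2,2-dimethyl-6-methylidenecyclohexyl]-3-methylpent-3-en-2-yl acetate
Conditions: LiBr, acetone, 56 °C
Reagents that add atoms: lithium bromide, [Li+].[Br-]
Why: Finkelstein-type SN2 displacement of the primary sulfonate by bromide; the neopentyl secondary bromide at C10 is inert to SN2 exchange and C2 is not involved.

## Compound list

1 | 2-methylcyclohex-2-en-1-one | CC1=CCCCC1=O | starting material
2 | (1R)-2-methylcyclohex-2-en-1-ol | CC1=CCCC[C@H]1O | intermediate
3 | tert-butyldimethyl{[(1R)-2-methylcyclohex-2-en-1-yl]oxy}silane | CC1=CCCC[C@H]1O[Si](C)(C)C(C)(C)C | intermediate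
4 | (4R)-4-[(tert-butyldimethylsilyl)oxy]-3-methylcyclohex-2-en-1-one | CC1=CC(=O)CC[C@H]1O[Si](C)(C)C(C)(C)C | intermediate
5 | methyl (4S)-2,2-dimethyl-1,3-dioxolane-4-carboxylate | COC(=O)[C@@H]1COC(C)(C)O1 | starting material
6 | (4S)-2,2-dimethyl-1,3-dioxolane-4-carbaldehyde | O=C[C@@H]1COC(C)(C)O1 | intermediate (not isolated)
7 | (4R)-4-ethynyl-2,2-dimethyl-1,3-dioxolane | C#C[C@@H]1COC(C)(C)O1 | intermediate
8 | lithium 2-[(4R)-2,2-dimethyl-1,3-dioxolan-4-yl]ethyn-1-ide | [Li+].[C-]#C[C@@H]1COC(C)(C)O1 | intermediate (not isolated)
9 | methyl 3-[(4R)-2,2-dimethyl-1,3-dioxolan-4-yl]prop-2-ynoate | COC(=O)C#C[C@@H]1COC(C)(C)O1 | intermediate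
10 | methyl (2Z)-3-[(4R)-2,2-dimethyl-1,3-dioxolan-4-yl]but-2-enoate | COC(=O)/C=C(/C)[C@@H]1COC(C)(C)O1 | intermediate
11 | (2Z)-3-[(4R)-2,2-dimethyl-1,3-dioxolan-4-yl]but-2-en-1-ol | OC/C=C(/C)[C@@H]1COC(C)(C)O1 | intermediate
12 | (4R)-4-[(2Z)-4-bromobut-2-en-2-yl]-2,2-dimethyl-1,3-dioxolane | BrC/C=C(/C)[C@@H]1COC(C)(C)O1 | intermediate
13 | lithium (4R)-4-[(tert-butyldimethylsilyl)oxy]-3,3-dimethylcyclohex-1-en-1-olate | [Li+].[O-]C1=CC(C)(C)[C@H](O[Si](C)(C)C(C)(C)C)CC1 | intermediate (not isolated)
14 | (2S,4R)-4-[(tert-butyldimethylsilyl)oxy]-2-{(2Z)-3-[(4R)-2,2-dimethyl-1,3-dioxolan-4-yl]but-2-en-1-yl}-3,3-dimethylcyclohexan-1-one | O=C1CC[C@@H](O[Si](C)(C)C(C)(C)C)C(C)(C)[C@@H]1C/C=C(/C)[C@@H]2COC(C)(C)O2 | intermediate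
15 | tert-butyl{[(1R,3R)-3-{(2Z)-3-[(4R)-2,2-dimethyl-1,3-dioxolan-4-yl]but-2-en-1-yl}-2,2-dimethyl-4-methylidenecyclohexyl]oxy}dimethylsilane | C=C1CC[C@@H](O[Si](C)(C)C(C)(C)C)C(C)(C)[C@@H]1C/C=C(/C)[C@@H]2COC(C)(C)O2 | intermediate
16 | (1R,3R)-3-{(2Z)-3-[(4R)-2,2-dimethyl-1,3-dioxolan-4-yl]but-2-en-1-yl}-2,2-dimethyl-4-methylidenecyclohexan-1-ol | C=C1CC[C@@H](O)C(C)(C)[C@@H]1C/C=C(/C)[C@@H]2COC(C)(C)O2 | intermediate
17 | (4R)-4-{(2Z)-4-[(1R,3S)-3-bromo-2,2-dimethyl-6-methylidenecyclohexyl]but-2-en-2-yl}-2,2-dimethyl-1,3-dioxolane | C=C1CC[C@H](Br)C(C)(C)[C@@H]1C/C=C(/C)[C@@H]2COC(C)(C)O2 | intermediate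
18 | (2R,3Z)-5-[(1R,3S)-3-bromo-2,2-dimethyl-6-methylidenecyclohexyl]-3-methylpent-3-ene-1,2-diol | C=C1CC[C@H](Br)C(C)(C)[C@@H]1C/C=C(/C)[C@@H](O)CO | intermediate
19 | (2R,3Z)-5-[(1R,3S)-3-bromo-2,2-dimethyl-6-methylidenecyclohexyl]-2-hydroxy-3-methylpent-3-en-1-yl 4-methylbenzenesulfonate | C=C1CC[C@H](Br)C(C)(C)[C@@H]1C/C=C(/C)[C@@H](O)COS(=O)(=O)c2ccc(C)cc2 | intermediate (not isolated)
20 | (2R,3Z)-2-(acetyloxy)-5-[(1R,3S)-3-bromo-2,2-dimethyl-6-methylidenecyclohexyl]-3-methylpent-3-en-1-yl 4-methylbenzenesulfonate | C=C1CC[C@H](Br)C(C)(C)[C@@H]1C/C=C(/C)[C@@H](OC(C)=O)COS(=O)(=O)c2ccc(C)cc2 | intermediate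
21 | (2R,3Z)-1-bromo-5-[(1R,3S)-3-bromo-2,2-dimethyl-6-methylidenecyclohexyl]-3-methylpent-3-en-2-yl acetate | C=C1CC[C@H](Br)C(C)(C)[C@@H]1C/C=C(/C)[C@H](CBr)OC(C)=O | target

## Step count and least certain steps

Total: 15 steps. Longest linear sequence: 12 steps (5 → 21 through steps 4–8, 9 and 10–15); the ring branch 1 → 4 takes 3 steps.

**Step 9 (key step).** C-alkylation at the neopentyl enolate carbon may be slow. Proton transfer between product and enolate would then allow alkylation at the other α-carbon or O-alkylation, and residual copper species could consume the allylic bromide. Facial selectivity rests on conformational analysis and could be lower than expected; the C2 epimer would be separated at 14. The fallback separates the two bond formations and removes copper from the alkylation. It sets out from 4: cuprate addition in the presence of Me3SiCl should give tert-butyl{[(1R)-2,2-dimethyl-4-[(trimethylsilyl)oxy]cyclohex-3-en-1-yl]oxy}dimethylsilane F1, which is isolated. MeLi in THF (or benzyltrimethylammonium fluoride) then regenerates enolate 13 regiospecifically and salt-free, and alkylation with 12 in THF–HMPA comes back to the route at 14.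

**Step 3.** Hydrogen abstraction at the silyloxy-bearing C–H or at the methyl group, or over-oxidation, may erode the yield of the enone. The fallback replaces C–H oxidation by an epoxide-based 1,3-oxygen transposition. It sets out from 3: epoxidation with mCPBA anti to the silyl ether should give tert-butyl{[(1R,2R,6R)-1-methyl-7-oxabicyclo[4.1.0]heptan-2-yl]oxy}dimethylsilane F2. PhSeNa opens it at the less substituted carbon to (1S,2S,6R)-6-[(tert-butyldimethylsilyl)oxy]-1-methyl-2-(phenylselanyl)cyclohexan-1-ol F3. Oxidation with H2O2 and selenoxide elimination away from the carbinol gives (1R,6R)-6-[(tert-butyldimethylsilyl)oxy]-1-methylcyclohex-2-en-1-ol F4. Babler–Dauben oxidative transposition with pyridinium chlorochromate (C5H5NH[CrO3Cl]) comes back at 4.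

**Step 12.** Substitution at the neopentyl carbon competes with anti elimination toward C9 and with a 1,2-methyl shift from C11 if the oxyphosphonium ionises. The fallback uses a discrete sulfonate and an external nucleophile at low temperature. It sets out from 16: Tf2O and pyridine at −40 °C give (1R,3R)-3-{(2Z)-3-[(4R)-2,2-dimethyl-1,3-dioxolan-4-yl]but-2-en-1-yl}-2,2-dimethyl-4-methylidenecyclohexyl trifluoromethanesulfonate F6, which is displaced with LiBr in acetone at 0 °C with inversion, returning at 17.

**Step 10.** The carbonyl is flanked by a tertiary and, one bond further, a quaternary carbon, so methylenation may stall, and the Lewis-acidic reagent may cleave the acetonide. The fallback is a Peterson olefination. It sets out from 14: Me3SiCH2Li with CeCl3 adds to the ketone to give (2S,4R)-4-[(tert-butyldimethylsilyl)oxy]-2-{(2Z)-3-[(4R)-2,2-dimethyl-1,3-dioxolan-4-yl]but-2-en-1-yl}-3,3-dimethyl-1-[(trimethylsilyl)methyl]cyclohexan-1-ol F5 (either C1 epimer serves). Elimination with KH in THF comes back at 15.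

**Step 15.** The C2 acetate may participate in the displacement; opening of the resulting acetoxonium ion at allylic C2 would cause acetyl migration and misplace the bromide. The fallback removes the acyloxy neighbour from the displacement. It sets out from 18: hydroxy tosylate 19 is isolated and displaced with LiBr to (2R,3Z)-1-bromo-5-[(1R,3S)-3-bromo-2,2-dimethyl-6-methylidenecyclohexyl]-3-methylpent-3-en-2-ol F7, which is acetylated with Ac2O in pyridine at 0 °C to come back at 21.

## Further compounds

F1 | step 9 | tert-butyl{[(1R)-2,2-dimethyl-4-[(trimethylsilyl)oxy]cyclohex-3-en-1-yl]oxy}dimethylsilane | C[Si](C)(C)OC1=CC(C)(C)[C@H](O[Si](C)(C)C(C)(C)C)CC1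
F2 | step 3 | tert-butyl{[(1R,2R,6R)-1-methyl-7-oxabicyclo[4.1.0]heptan-2-yl]oxy}dimethylsilane | C[C@@]12O[C@@H]1CCC[C@H]2O[Si](C)(C)C(C)(C)C
F3 | step 3 | (1S,2S,6R)-6-[(tert-butyldimethylsilyl)oxy]-1-methyl-2-(phenylselanyl)cyclohexan-1-ol | C[C@@]1(O)[C@@H]([Se]c2ccccc2)CCC[C@H]1O[Si](C)(C)C(C)(C)C
F4 | step 3 | (1R,6R)-6-[(tert-butyldimethylsilyl)oxy]-1-methylcyclohex-2-en-1-ol | C[C@@]1(O)C=CCC[C@H]1O[Si](C)(C)C(C)(C)C
F5 | step 10 | (2S,4R)-4-[(tert-butyldimethylsilyl)oxy]-2-{(2Z)-3-[(4R)-2,2-dimethyl-1,3-dioxolan-4-yl]but-2-en-1-yl}-3,3-dimethyl-1-[(trimethylsilyl)methyl]cyclohexan-1-ol (C1 epimers) | C[Si](C)(C)CC1(O)CC[C@@H](O[Si](C)(C)C(C)(C)C)C(C)(C)[C@@H]1C/C=C(/C)[C@@H]2COC(C)(C)O2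
F6 | step 12 | (1R,3R)-3-{(2Z)-3-[(4R)-2,2-dimethyl-1,3-dioxolan-4-yl]but-2-en-1-yl}-2,2-dimethyl-4-methylidenecyclohexyl trifluoromethanesulfonate | C=C1CC[C@@H](OS(=O)(=O)C(F)(F)F)C(C)(C)[C@@H]1C/C=C(/C)[C@@H]2COC(C)(C)O2
F7 | step 15 | (2R,3Z)-1-bromo-5-[(1R,3S)-3-bromo-2,2-dimethyl-6-methylidenecyclohexyl]-3-methylpent-3-en-2-ol | C=C1CC[C@H](Br)C(C)(C)[C@@H]1C/C=C(/C)[C@@H](O)CBr
A1 | alternative 1 | (2R,3Z,6E)-1-bromo-3,7,11-trimethyldodeca-3,6,10-trien-2-yl acetate | CC(C)=CCC/C(C)=C/C/C=C(/C)[C@@H](OC(C)=O)CBr
A2 | alternative 2 | {(4R)-4-[(tert-butyldimethylsilyl)oxy]-3,3-dimethylcyclohex-1-en-1-yl}methanol | OCC1=CC(C)(C)[C@H](O[Si](C)(C)C(C)(C)C)CC1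
A3 | alternative 2 | ethyl 2-{(1R,3R)-3-[(tert-butyldimethylsilyl)oxy]-2,2-dimethyl-6-methylidenecyclohexyl}acetate | C=C1CC[C@@H](O[Si](C)(C)C(C)(C)C)C(C)(C)[C@@H]1CC(=O)OCC
A4 | alternative 3 | (1R,5R)-6,6-dimethyl-2-methylidenebicyclo[3.1.1]heptane | C=C1CC[C@H](C2)C(C)(C)[C@@H]12
A5 | alternative 3 | (1S,3R)-1-bromo-3-(bromomethyl)-2,2-dimethyl-4-methylidenecyclohexane | C=C1CC[C@H](Br)C(C)(C)[C@@H]1CBr
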